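## Retrosynthetic overview

1. Numbering: pyrrolidine C1–C3, N4, azepine C5–C9, ring fusion C9a. Spiro lactone: O–C9–C10H2–C11H(CH3)–C12(=O). Side-chain lactone: C18(O)–C19–C20H(CH3)–C21(=O). The butenolide is fused on C5–C6.
2. Butenolide and C5 aminal (last): the target opens to pyruvic acid and the C5=C6 enamine, which comes from chemoselective half-reduction of the C5 lactam of a bis-lactone lactam.
3. Side-chain lactone: C3–C18 is cut to 3-methyl-2-silyloxyfuran and a C3 N-acyliminium ion (from anodic C3–H methoxylation); hydrogenation then sets C20.
4. Spiro lactone (key): a propionate C–C(=O)–O unit is laid across an exocyclic C9=C10 methylene of the azepinone ring, in a formal (3+2) radical–polar crossover annulation with a chiral 2-iodopropionimide. Enabling feature: C9 carries both the ring oxygen and the C10 methylene, so it maps onto a 1,1-disubstituted alkene whose CH2 end takes the radical and whose C9 end becomes a tertiary cation; C9 sits beside the ring-fusion stereocentre C9a, and the N4 lone pair is tied up in the C5 lactam.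
5. The 9-methylidene bicyclic lactam comes from N-Boc-L-proline (C9a; carboxyl carbon = C9) by thioester–alkylzinc ketone synthesis, methylenation and lactamisation. Ring order: pyrrolidine (chiral pool), azepinone, spiro lactone, side-chain lactone, butenolide.

Key step: step 7

Remark (assumption): the aminal centre C5 is taken to be configurationally labile through reversible opening to the iminium carboxylate. Its configuration is therefore settled by equilibration, and the (5S) form, with the C5–O bond pseudo-axial and aligned with the N4 lone pair, is assumed to be the more stable one.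

## Route

Step 1
Reactants: 1 N-Boc-L-proline
Product: 2 S-ethyl (2S)-1-(tert-butoxycarbonyl)pyrrolidine-2-carbothioate
Conditions: EtSH, DCC, DMAP (cat.), CH2Cl2, 0 °C → rt
Reagents that add atoms: ethanethiol, CCS
Why: Steglich-type thioesterification of a urethane-protected amino acid, which is not prone to azlactone racemisation, so C9a (S) is carried over from L-proline.

Step 2
Reactants: 2 S-ethyl thioester; 3 tert-butyl 4-bromobutanoate
Product: 5 tert-butyl (2S)-2-(5-tert-butoxy-5-oxopentanoyl)pyrrolidine-1-carboxylate, via alkylzinc bromide 4 (not isolated)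
Conditions: 3, Zn dust, LiCl, THF, 40 °C; then 2, PdCl2(PPh3)2 (5 mol %), toluene–THF, rt
Reagents that add atoms: none
Why: Fukuyama coupling, in which Pd(0) inserts into the C–S bond and the mild alkylzinc reagent (from LiCl-assisted zinc insertion) transfers its alkyl group without attacking ester, carbamate or the new ketone and without enolising the α-amino ketone.

Step 3
Reactants: 5 keto ester
Product: 6 tert-butyl (2S)-2-(6-tert-butoxy-6-oxohex-1-en-2-yl)pyrrolidine-1-carboxylate
Conditions: Ph3PCH3Br, KHMDS (slight deficit), THF, −78 → 0 °C
Reagents that add atoms: methyltriphenylphosphonium bromide, C[P+](c1ccccc1)(c1ccccc1)c1ccccc1.[Br-]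
Why: Wittig methylenation with the non-stabilised ylide attacks only the ketone (ester and carbamate are inert), and the deficit of base at low temperature limits enolisation at C9a.

Step 4
Reactants: 6 Boc-protected alkene ester
Product: 8 (9aS)-9-methylideneoctahydro-5H-pyrrolo[1,2-a]azepin-5-one, via amino acid trifluoroacetate 7 (not isolated)
Conditions: TFA–CH2Cl2 (1:2), 0 °C → rt, evaporate; then EDC·HCl, HOAt (cat.), i-Pr2NEt, CH2Cl2 (2 mM), rt
Reagents that add atoms: none
Why: Acidolysis removes Boc and tert-butyl ester together (the allylic ammonium group deactivates the alkene towards protonation), and carbodiimide lactamisation at high dilution closes the seven-membered ring, helped by the sp2 carbon C9 in the chain.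

Step 5
Reactants: 9 (4S)-4-(diphenylmethyl)-1,3-oxazolidin-2-one; 10 2-bromopropanoyl bromide (racemic)
Product: 12 (4S)-3-(2-bromopropanoyl)-4-(diphenylmethyl)-1,3-oxazolidin-2-one (both C–Br epimers), via lithium oxazolidinide 11 (not isolated)
Conditions: n-BuLi, THF, −78 °C; then 10, −78 → 0 °C
Reagents that add atoms: none
Why: Standard N-acylation of a lithiated oxazolidinone; the C–Br centre needs no control because it later becomes a planar radical.

Step 6
Reactants: 12 bromo imide
Product: 13 (4S)-4-(diphenylmethyl)-3-(2-iodopropanoyl)-1,3-oxazolidin-2-one (both C–I epimers)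
Conditions: NaI, acetone, rt, dark
Reagents that add atoms: sodium iodide, [Na+].[I-]
Why: Finkelstein exchange driven by precipitation of NaBr gives the iodide, which is the faster atom donor and leads to a tertiary iodide that ionises without an added halophile.

Step 7
Reactants: 8 9-methylidene bicyclic lactam; 13 iodo imide
Product: 16 (9S,9aS,11R)-spiro-lactone lactam [octahydro-5H-pyrrolo[1,2-a]azepin-5-one with C9 spiro-joined to a γ-butyrolactone: O on C9 then C10H2 then C11H(CH3) then C12=O], via tertiary C9 iodide 14 (not isolated), via O-alkylated imide salt 15 (not isolated)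
Conditions: 13 (1.5 equiv), Yb(OTf)3 (2.5 equiv), 2,6-di-tert-butylpyridine, Et3B (cat.)/air, CH2Cl2–THF (4:1), −40 °C → rt; then H2O, NaHCO3
Reagents that add atoms: water, O
Why: Proposed new method: Et3B/O2 abstracts iodine from the Yb(III)-chelated imide 13, the electrophilic α-imide radical adds to the C10 terminus of the exocyclic C9=C10 alkene, iodine-atom transfer gives tertiary iodide 14, this ionises on warming so that the acyl oxygen of the imide captures C9 to give 15, and water cleaves 15 to lactone 16 with release of the auxiliary, overall a formal (3+2) radical–polar crossover annulation of a propionate C–C–O unit across the alkene. The closest known reaction types are the Lewis-acid-promoted atom-transfer addition and allylation of α-halo N-acyloxazolidinones, the iodine-atom-transfer lactone annulation of 2-iodo amides and acids with alkenes, and the halolactonisation of unsaturated N-acyloxazolidinones with loss of the auxiliary; what is new is their merger in one flask. The only ring closed is the γ-lactone, by 5-exo capture of the planar tertiary C9 cation by the carbonyl oxygen. C11 (R) is set by the (4S)-auxiliary: in the chelate both carbonyl groups are syn, the radical methyl group points away from the ring nitrogen, the CHPh2 group covers one face and the alkene adds to the other, in the same sense as enolate alkylation of such imides. C9 (S) is set by C9a: allylic 1,3-strain holds H-9a in the plane of the cation next to C10, one lobe is then covered by the C1 methylene of the pyrrolidine, oxygen enters anti to the C9a–C1 bond, and both epimers of 14 converge on this one cation. The step needs terminal radical attack, secured by the 1,1-disubstitution, and capture faster than hydride shift or proton loss, secured by the five-membered transition state, by H-9a lying orthogonal to the empty orbital, and by the C5 lactam, which withdraws the N4 lone pair (no aziridinium ion, no amine oxidation or alkylation).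

Step 8
Reactants: 16 spiro-lactone lactam
Product: 17 3-methoxy derivative of 16 (both C3 epimers)
Conditions: graphite anode, Pt cathode, Et4NOTs, MeOH, undivided cell, constant current, 2.5 F/mol, 10 °C
Reagents that add atoms: methanol, CO
Why: Shono oxidation, in which two-electron oxidation of the lactam nitrogen is followed by loss of a proton from the open C3 methylene rather than from the neopentyl-type C9a methine and by capture with methanol; both C3 epimers serve in step 10.

Step 9
Reactants: 18 3-methylfuran-2(5H)-one
Product: 19 triisopropyl[(3-methylfuran-2-yl)oxy]silane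
Conditions: TIPSOTf, Et3N, CH2Cl2, 0 °C
Reagents that add atoms: triisopropylsilyl trifluoromethanesulfonate, CC(C)[Si](C(C)C)(C(C)C)OS(=O)(=O)C(F)(F)F
Why: Soft enolisation of the butenolide with silyl triflate and amine gives the aromatic 2-silyloxyfuran.

Step 10
Reactants: 17 3-methoxy lactam; 19 silyloxyfuran
Product: 21 (3S,9S,9aS,11R,18S)-butenolide adduct [16 bearing at C3 a 4-methyl-5-oxo-2,5-dihydrofuran-2-yl group; 3,9a-trans; C3/C18 threo], via N-acyliminium triflate 20 (not isolated)
Conditions: TIPSOTf (10 mol %), CH2Cl2, −78 → −40 °C
Reagents that add atoms: none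
Why: Vinylogous Mukaiyama–Mannich reaction, in which the furan attacks ion 20 through its C5 on the pyrrolidine face of H-9a, anti to the quaternary C9 (sets C3 S, 3,9a-trans), and the usual open transition state of 2-silyloxyfurans with five-membered N-acyliminium ions favours the threo adduct (sets C18 S).

Step 11
Reactants: 21 butenolide adduct
Product: 22 (3S,9S,9aS,11R,18S,20S)-bis-lactone lactam [16 bearing at C3 a cis-4-methyl-5-oxotetrahydrofuran-2-yl group]
Conditions: H2 (1 atm), 5% Rh/Al2O3, EtOAc, rt
Reagents that add atoms: none
Why: Heterogeneous syn-hydrogenation of the only C=C bond takes place on the butenolide face opposite to the bulky C18 substituent, which places the C20 methyl group cis to C3 (20S), and rhodium limits allylic C–O hydrogenolysis.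

Step 12
Reactants: 22 bis-lactone lactam; 23 pyruvic acid
Product: 26 target (3S,5S,9S,9aS,11R,18S,20S), via O-silyl hemiaminal 24 (not isolated), via C5=C6 enamine 25 (not isolated)
Conditions: IrCl(CO)(PPh3)2 (1 mol %), (Me2SiH)2O, toluene, rt, evaporate; then pyruvic acid, 4 Å MS, CH2Cl2, rt → 40 °C
Reagents that add atoms: none
Why: Proposed new method: the iridium-catalysed hydrosilylation reduces the tertiary lactam in preference to the two lactones and stops at O-silyl hemiaminal 24, which loses silanol to enamine 25; C6 of 25 should add to the keto group of pyruvic acid, the nitrogen lone pair then expels water as in an amine-mediated aldol condensation, and the carboxylate of the Z-configured conjugated iminium ion closes on C5 (the E isomer equilibrates through the dienamine), the reversible closure setting C5 (S) under thermodynamic control; the closest known reaction types are the reductive functionalisation of lactams through such enamines and the amine-mediated condensation of enolisable aldehydes with glyoxylic acid to 5-amino- and 5-hydroxyfuran-2(5H)-ones.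

## Compound list

1 | N-Boc-L-proline, (2S)-1-(tert-butoxycarbonyl)pyrrolidine-2-carboxylic acid | CC(C)(C)OC(=O)N1CCC[C@H]1C(=O)O | starting material
2 | S-ethyl (2S)-1-(tert-butoxycarbonyl)pyrrolidine-2-carbothioate | CCSC(=O)[C@@H]1CCCN1C(=O)OC(C)(C)C | intermediate
3 | tert-butyl 4-bromobutanoate | CC(C)(C)OC(=O)CCCBr | starting material
4 | (4-tert-butoxy-4-oxobutyl)zinc bromide (not isolated) | CC(C)(C)OC(=O)CCC[Zn]Br | intermediate
5 | tert-butyl (2S)-2-(5-tert-butoxy-5-oxopentanoyl)pyrrolidine-1-carboxylate | CC(C)(C)OC(=O)CCCC(=O)[C@@H]1CCCN1C(=O)OC(C)(C)C | intermediate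
6 | tert-butyl (2S)-2-(6-tert-butoxy-6-oxohex-1-en-2-yl)pyrrolidine-1-carboxylate | C=C(CCCC(=O)OC(C)(C)C)[C@@H]1CCCN1C(=O)OC(C)(C)C | intermediate
7 | 5-[(2S)-pyrrolidin-2-yl]hex-5-enoic acid trifluoroacetate (not isolated) | C=C(CCCC(=O)O)[C@@H]1CCCN1.OC(=O)C(F)(F)F | intermediate
8 | (9aS)-9-methylideneoctahydro-5H-pyrrolo[1,2-a]azepin-5-one | C=C1CCCC(=O)N2CCC[C@@H]12 | intermediate
9 | (4S)-4-(diphenylmethyl)-1,3-oxazolidin-2-one | O=C1OC[C@H](C(c2ccccc2)c2ccccc2)N1 | starting material
10 | 2-bromopropanoyl bromide (racemic) | CC(Br)C(=O)Br | starting material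
11 | lithium salt of 9 (not isolated) | [Li]N1C(=O)OC[C@@H]1C(c1ccccc1)c1ccccc1 | intermediate
12 | (4S)-3-(2-bromopropanoyl)-4-(diphenylmethyl)-1,3-oxazolidin-2-one, both C–Br epimers | CC(Br)C(=O)N1C(=O)OC[C@@H]1C(c1ccccc1)c1ccccc1 | intermediate
13 | (4S)-4-(diphenylmethyl)-3-(2-iodopropanoyl)-1,3-oxazolidin-2-one, both C–I epimers | CC(I)C(=O)N1C(=O)OC[C@@H]1C(c1ccccc1)c1ccccc1 | intermediate
14 | (4S)-4-(diphenylmethyl)-3-{(2R)-3-[(9aS)-9-iodo-5-oxooctahydro-1H-pyrrolo[1,2-a]azepin-9-yl]-2-methylpropanoyl}-1,3-oxazolidin-2-one, both C9 epimers (not isolated) | C[C@H](CC1(I)CCCC(=O)N2CCC[C@@H]12)C(=O)N1C(=O)OC[C@@H]1C(c1ccccc1)c1ccccc1 | intermediate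
15 | (9S,9aS,11R)-O-alkylated imide iodide: spiro 4,5-dihydrofuran-1-ium ring (O+ on C9) bearing the oxazolidinone nitrogen on C12 (not isolated) | O=C1CCC[C@]2(C[C@@H](C)C(=[O+]2)N2C(=O)OC[C@@H]2C(c2ccccc2)c2ccccc2)[C@@H]2CCCN12.[I-] | intermediate
16 | (9S,9aS,11R)-spiro-lactone lactam | O=C1CCC[C@]2(C[C@@H](C)C(=O)O2)[C@@H]2CCCN12 | intermediate
17 | 3-methoxy derivative of 16, both C3 epimers | O=C1CCC[C@]2(C[C@@H](C)C(=O)O2)[C@@H]2CCC(OC)N12 | intermediate
18 | 3-methylfuran-2(5H)-one | CC1=CCOC1=O | starting material
19 | triisopropyl[(3-methylfuran-2-yl)oxy]silane | Cc1ccoc1O[Si](C(C)C)(C(C)C)C(C)C | intermediate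
20 | C3=N4 N-acyliminium triflate of 16 (not isolated) | O=C1CCC[C@]2(C[C@@H](C)C(=O)O2)[C@@H]2CCC=[N+]12.[O-]S(=O)(=O)C(F)(F)F | intermediate
21 | (3S,9S,9aS,11R,18S)-butenolide adduct | O=C1CCC[C@]2(C[C@@H](C)C(=O)O2)[C@@H]2CC[C@@H]([C@@H]3C=C(C)C(=O)O3)N12 | intermediate
22 | (3S,9S,9aS,11R,18S,20S)-bis-lactone lactam | O=C1CCC[C@]2(C[C@@H](C)C(=O)O2)[C@@H]2CC[C@@H]([C@@H]3C[C@H](C)C(=O)O3)N12 | intermediate
23 | pyruvic acid | CC(=O)C(=O)O | starting material
24 | C5 O-(1,1,3,3-tetramethyldisiloxanyl) hemiaminal of 22, both C5 epimers (not isolated) | C[SiH](C)O[Si](C)(C)OC1CCC[C@]2(C[C@@H](C)C(=O)O2)[C@@H]2CC[C@@H]([C@@H]3C[C@H](C)C(=O)O3)N12 | intermediate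
25 | C5=C6 enamine derived from 22 (not isolated) | C1=CCC[C@]2(C[C@@H](C)C(=O)O2)[C@@H]2CC[C@@H]([C@@H]3C[C@H](C)C(=O)O3)N12 | intermediate
26 | target, (3S,5S,9S,9aS,11R,18S,20S) | CC1=C2CC[C@]3(C[C@@H](C)C(=O)O3)[C@@H]3CC[C@@H]([C@@H]4C[C@H](C)C(=O)O4)N3[C@H]2OC1=O | target

## Step count and risks

Total step count: 12. Longest linear sequence: 9 (steps 1, 2, 3, 4, 7, 8, 10, 11, 12).

**Step 7.**
- Risk: capture of the C9 cation by the weakly nucleophilic, metal-bound imide oxygen may be slower than proton loss or hydride migration from C9a. Competition of the lactam carbonyl for Yb(III) may also erode chelate control at C11.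
- Fallback (known chemistry, no carbocation), setting out from 8: epoxidation with mCPBA on the alkene face anti to C1 should give the spiro-epoxide F1. Sodium diethyl methylmalonate in ethanol opens it at C10, and the tertiary alkoxide lactonises to the 11-ethoxycarbonyl spiro-lactone F2. Saponification, acidification and thermal decarboxylation should then give 16 together with its 11-epimer F3, which is equilibrated with DBU and recycled. The route is rejoined at 16.

**Step 12.**
- Risk: protonation of the enamine by the acid, followed by Mannich-type attack of enolised pyruvic acid at C5 or self-condensation of the enamine, may outrun C6–C bond formation. The C5 equilibrium may also be unfavourable.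
- Fallback, setting out from 22: enamine 25 is generated in the same way, freed from silane and treated under neutral aprotic conditions with ethyl pyruvate (Stork-type enamine addition to an activated ketone) to give the hydroxy ester enamine F4. Aqueous trifluoroacetic acid in THF then converts the enamine into the C5 hemiaminal, which lactonises with loss of ethanol and dehydrates. The route is rejoined at 26.

**Step 8.**
- Risk: loss of regiocontrol (oxidation at the C9a methine) or over-oxidation to the enamide during electrolysis.
- Fallback, setting out from 16: RuO2 (cat.)/NaIO4 in EtOAc–water oxidises the C3 methylene of the N-acylpyrrolidine to the 3,5-dioxo imide F5. NaBH4 in methanol at −20 °C reduces the less hindered five-ring carbonyl to the 3-hydroxy lactam F6. Methanol with PPTS exchanges OH for OMe, and the route is rejoined at 17.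

## Further compounds

F1 | step 7 | (9R,9aS)-spiro-epoxide of 8, oxirane oxygen on C9 on the face anti to C1 | O=C1CCC[C@]2(CO2)[C@@H]2CCCN12
F2 | step 7 | 11-ethoxycarbonyl derivative of 16, both C11 epimers | O=C1CCC[C@]2(CC(C)(C(=O)OCC)C(=O)O2)[C@@H]2CCCN12
F3 | step 7 | (9S,9aS,11S)-epimer of 16 | O=C1CCC[C@]2(C[C@H](C)C(=O)O2)[C@@H]2CCCN12
F4 | step 12 | ethyl 2-hydroxy-2-(C6 of enamine 25)propanoate, both carbinol epimers | C1=C(C(C)(O)C(=O)OCC)CC[C@]2(C[C@@H](C)C(=O)O2)[C@@H]2CC[C@@H]([C@@H]3C[C@H](C)C(=O)O3)N12
F5 | step 8 | 3,5-dioxo imide derived from 16 | O=C1CCC[C@]2(C[C@@H](C)C(=O)O2)[C@@H]2CCC(=O)N12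
F6 | step 8 | 3-hydroxy lactam derived from 16, both C3 epimers | O=C1CCC[C@]2(C[C@@H](C)C(=O)O2)[C@@H]2CCC(O)N12
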